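**Plan**

1. Numbering used below: C1 = ester-bearing alkene carbon, then C2(H)=, C3H2, C4H2, C5 (butenolide α-carbon), C6H=, C7H–O (lactone carbinol), C8H2, C9(CH3)=C10H–C11H=C12(iPr), C13H2, C14H(OH); ring A = 14-membered carbocycle, ring B = butenolide.
2. Cuts: C12–C13 (ring A, last C–C bond: dienyl iodide + primary alkyl iodide); C5=C6 and the lactone C–O (ring B: ester, then RCM); CO2Me on C1 and H on C2 across a C1≡C2 alkyne; C14–C1 (ynone); C11=C12 (Wittig); C10–C11 and C9–CH3 (carboalumination/formaldehyde); C8–C9 (epoxide opening); C6=CH2 (ylide carbon).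
3. Forward: the west alcohol (C6–C12) and the east acid (C1–C5, C13, C14) are made separately and joined as an ester; ring B is closed by RCM; ring A is closed last by nickel-electrocatalysed reductive coupling C12–C13; desilylation ends the route.
4. Enabling feature: C13 is a lone CH2 between the oxygenated C14 and the fully substituted sp2 carbon C12 at the end of the C9–C12 diene, so the bond maps onto a stereodefined alkenyl iodide and a β-silyloxy primary radical (an organometallic at C13 would lose the C14 oxygen), while ring B and the C1=C2, C9=C10 and C11=C12 alkenes stiffen the open chain.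
5. Stereochemistry: C7 (R) from (R)-epichlorohydrin; C14 (S in the target) from Noyori transfer hydrogenation of an α-chloro ynone; C1=C2 (Z) from trans-hydrostannation/carbonylation; C9=C10 (E) from syn-carboalumination; C11=C12 from a Stork–Zhao-type iodo-Wittig reaction, retained in the coupling.

Key step: step 17

**Route**

Step 1
Reactants: 1 (R)-epichlorohydrin; 2 ethynyltrimethylsilane
Product: 4 (R)-1-chloro-5-(trimethylsilyl)pent-4-yn-2-ol, via lithium (trimethylsilyl)acetylide 3 (not isolated)
Conditions: nBuLi, THF, −78 °C; BF3·OEt2; then 1, −78 °C; aq. NH4Cl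
Reagents that add atoms: none
Why: Yamaguchi-type BF3-mediated acetylide opening of the epoxide at its CH2 terminus should leave the stereocentre untouched, so C7 comes from the chiral pool.

Step 2
Reactants: 4
Product: 7 (R)-hex-1-en-5-yn-3-ol, via epoxide 5 (not isolated), via silyl enynol 6 (not isolated)
Conditions: Me3S+ I− (3.5 equiv), nBuLi (3.3 equiv), THF, −10 °C to rt; then K2CO3, MeOH, rt
Reagents that add atoms: trimethylsulfonium iodide, C[S+](C)C.[I-]
Why: dimethylsulfonium methylide should close the chlorohydrin to the epoxide, open it at CH2 and eliminate Me2S from the betaine (sulfonium-ylide one-carbon homologation of an epoxide to an allylic alcohol) without touching C7, and methanolysis then frees the alkyne.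

Step 3
Reactants: 7
Product: 10 (2E,5R)-3-methylhepta-2,6-diene-1,5-diol, via alkenylalane 8 (not isolated), via lithium alanate 9 (not isolated)
Conditions: Me3Al (3 equiv), Cp2ZrCl2 (0.25 equiv), CH2Cl2, 0 °C to rt; then nBuLi, THF, −78 °C; (CH2O)n, rt; aq. HCl
Reagents that add atoms: trimethylaluminium, C[Al](C)C; paraformaldehyde (as formaldehyde), C=O
Why: Negishi zirconium-catalysed carboalumination adds CH3 and Al syn across the terminal alkyne (CH3 to the internal carbon) and the alanate is hydroxymethylated with retention, which should fix the C9=C10 (E) geometry.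

Step 4
Reactants: 10
Product: 11 (2E,5R)-5-hydroxy-3-methylhepta-2,6-dienal
Conditions: TEMPO (cat.), PhI(OAc)2, CH2Cl2, rt
Reagents that add atoms: none
Why: oxoammonium oxidation (TEMPO/PhI(OAc)2) is selective for the primary allylic alcohol over the secondary one and should not isomerise the enal.

Step 5
Reactants: 11; 12 isobutyltriphenylphosphonium bromide
Product: 16 (3R,5E,7Z)-8-iodo-5,9-dimethyldeca-1,5,7-trien-3-ol, via ylide 13 (not isolated), via iodophosphonium iodide 14 (not isolated), via iodo ylide 15 (not isolated)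
Conditions: 12 (2.6 equiv), nBuLi, THF, rt; I2, −78 °C; NaHMDS, −78 to −20 °C; then 11, −78 °C to rt
Reagents that add atoms: iodine, II
Why: Stork–Zhao-type Wittig olefination with an α-iodo ylide is kinetically Z-selective (iodine cis to the C10 chain), so it should place the isopropyl group trans to C10, the excess ylide covering the free hydroxyl.

Step 6
Reactants: 17 hept-1-en-6-yne; 18 2-chloro-N-methoxy-N-methylacetamide
Product: 21 1-chloronon-8-en-3-yn-2-one, via lithium acetylide 19 (not isolated), via tetrahedral adduct 20 (not isolated)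
Conditions: nBuLi, THF, −78 °C; then 18, −78 to −40 °C; cold aq. NH4Cl
Reagents that add atoms: none
Why: Weinreb ketone synthesis, in which the chelated tetrahedral adduct should hold until work-up and so stop at the ketone.

Step 7
Reactants: 21
Product: 22 (R)-1-chloronon-8-en-3-yn-2-ol
Conditions: RuCl[(S,S)-TsDPEN](p-cymene) (2 mol%), HCO2H/Et3N (5:2), CH2Cl2, 0 °C to rt
Reagents that add atoms: none
Why: Noyori asymmetric transfer hydrogenation, in which the alkynyl group takes the π-site of the (S,S)-catalyst as the aryl group of α-chloroacetophenones does, should deliver hydride to the face that gives the (R)-chlorohydrin, the future C14.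

Step 8
Reactants: 22
Product: 23 (2S,3Z)-1-chloro-3-(tributylstannyl)nona-3,8-dien-2-ol
Conditions: Bu3SnH, [Cp*RuCl]4 (cat.), CH2Cl2, rt
Reagents that add atoms: tributyltin hydride, CCCC[SnH](CCCC)CCCC
Why: ruthenium-catalysed hydroxyl-directed trans-hydrostannation of a propargylic alcohol should put tin on the alkyne carbon next to the carbinol and hydrogen anti to it, leaving the terminal alkene and the chloride alone.

Step 9
Reactants: 23
Product: 24 methyl (2Z)-2-[(1R)-2-chloro-1-hydroxyethyl]octa-2,7-dienoate
Conditions: Pd(OAc)2 (cat.), Ph3As (cat.), 1,4-benzoquinone, CF3CO2H (cat.), CO (1 atm), MeOH, rt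
Reagents that add atoms: carbon monoxide, [C-]#[O+]; methanol, CO
Why: hydroxyl-assisted oxidative palladium-catalysed methoxycarbonylation of the alkenylstannane (carbonylative Stille-type) replaces tin by CO2Me with retention, which should give the (Z)-enoate of the target (ester cis to C3).

Step 10
Reactants: 24
Product: 25 methyl (2Z)-2-[(1R)-1-(tert-butyldimethylsilyloxy)-2-chloroethyl]octa-2,7-dienoate
Conditions: TBSOTf, 2,6-lutidine, CH2Cl2, −78 to 0 °C
Reagents that add atoms: tert-butyldimethylsilyl triflate, CC(C)(C)[Si](C)(C)OS(=O)(=O)C(F)(F)F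
Why: standard silyl ether formation, which protects C14–OH and blocks epoxide formation from the chlorohydrin.

Step 11
Reactants: 25
Product: 26 methyl (2Z)-2-[(1R)-1-(tert-butyldimethylsilyloxy)-2-chloroethyl]-7-oxohept-2-enoate
Conditions: OsO4 (cat.), NaIO4, 2,6-lutidine, dioxane/H2O, rt
Reagents that add atoms: osmium tetroxide (catalytic oxygen carrier), O=[Os](=O)(=O)=O; sodium periodate, [Na+].[O-][I](=O)(=O)=O
Why: Lemieux–Johnson cleavage, in which the monosubstituted alkene should react far faster than the trisubstituted, electron-poor enoate.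

Step 12
Reactants: 26
Product: 27 methyl (2Z)-2-[(1R)-1-(tert-butyldimethylsilyloxy)-2-chloroethyl]-6-formylhepta-2,6-dienoate
Conditions: aq. CH2O (37%), pyrrolidine (10 mol%), propionic acid (10 mol%), iPrOH, 45 °C
Reagents that add atoms: formaldehyde, C=O
Why: organocatalytic Mannich condensation (α-methylenation of the aldehyde through its enamine) should install the methylene on C5.

Step 13
Reactants: 27
Product: 28 (5Z)-6-[(1R)-1-(tert-butyldimethylsilyloxy)-2-chloroethyl]-7-methoxy-2-methylidene-7-oxohept-5-enoic acid
Conditions: NaClO2, NaH2PO4, 2-methylbut-2-ene, tBuOH/H2O, 0 °C to rt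
Reagents that add atoms: sodium chlorite, [Na+].[O-]Cl=O
Why: Pinnick oxidation converts the 2-substituted acrolein into the acrylic acid without touching the alkenes, the chloride or the silyl ether.

Step 14
Reactants: 28; 16
Product: 29 (3R,5E,7Z)-8-iodo-5,9-dimethyldeca-1,5,7-trien-3-yl ester of acid 28 (acyl group on the C7 oxygen)
Conditions: EDC·HCl, DMAP (cat.), CH2Cl2, 0 °C to rt
Reagents that add atoms: none
Why: Steglich-type carbodiimide esterification of the secondary allylic alcohol, in which no stereocentre is touched.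

Step 15
Reactants: 29
Product: 30 methyl (2Z)-2-[(1R)-1-(tert-butyldimethylsilyloxy)-2-chloroethyl]-5-{(5R)-5-[(2E,4Z)-5-iodo-2,6-dimethylhepta-2,4-dien-1-yl]-2-oxo-2,5-dihydrofuran-3-yl}pent-2-enoate
Conditions: second-generation Hoveyda–Grubbs catalyst, RuCl2(H2IMes)(=CH–C6H4–2-OiPr) (10 mol%), toluene, 80 °C, 5 mM
Reagents that add atoms: none
Why: ring-closing metathesis between the vinyl group on C7 and the acrylate methylene should close ring B with loss of ethene, the trisubstituted enoate and iododiene alkenes being inert.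

Step 16
Reactants: 30
Product: 31 methyl (2Z)-2-[(1R)-1-(tert-butyldimethylsilyloxy)-2-iodoethyl]-5-{(5R)-5-[(2E,4Z)-5-iodo-2,6-dimethylhepta-2,4-dien-1-yl]-2-oxo-2,5-dihydrofuran-3-yl}pent-2-enoate
Conditions: NaI (10 equiv), butan-2-one, 80 °C, dark
Reagents that add atoms: sodium iodide, [Na+].[I-]
Why: Finkelstein exchange at the primary chloride, driven by precipitation of NaCl, should leave the alkenyl iodide and ring B untouched.

Step 17
Reactants: 31
Product: 32 O-tert-butyldimethylsilyl ether of the target (ring A closed, silyl ether on the C14 oxygen)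
Conditions: NiBr2·glyme (20 mol%), 4,4'-di-tert-butyl-2,2'-bipyridine (24 mol%), NaI (electrolyte), DMA, undivided cell, Zn anode, RVC cathode, constant current (about 2.5 F/mol), rt, 31 added by syringe pump (final concentration 2 mM or less)
Reagents that add atoms: none
Why: Proposed new method: cathodically generated zerovalent nickel should insert into the C12–I bond of the dienyl iodide with retention, a monovalent nickel species should abstract iodine from C13 to give the primary β-silyloxy radical, and capture of that radical by the alkenylnickel followed by reductive elimination from trivalent nickel forms C12–C13. The closest known reaction type is the intermolecular nickel-catalysed reductive cross-electrophile coupling of alkenyl halides with primary alkyl halides (zinc powder or a cathode as reductant), which has apparently not been used to close a macrocycle. Ring A (14-membered carbocycle) is closed by C(sp2)–C(sp3) reductive elimination at nickel, an end-to-end macrocyclisation with no exo/endo choice, giving the bridged bicycle with ring B already in place. No stereocentre is formed: C7 and C14 are spectators, and the C11=C12 geometry set in step 5 should be carried through because insertion and elimination at nickel are stereoretentive. The step needs cyclisation to win over oligomerisation and hydrodeiodination, which syringe-pump addition and a current-limited radical flux should secure, and a clean division of roles between the two C–I bonds, which is inherent (two-electron insertion at sp2 carbon, halogen-atom abstraction at sp3 carbon). The substrate helps because ring B, the diene and the (Z)-enoate stiffen the chain, the C13 radical can neither expel the silyloxy group nor close onto C1=C2 (three- or four-membered rings), and ring B and the enoate should not be reduced at the potential of the nickel couple.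

Step 18
Reactants: 32
Product: 33 CNP0173999.1 (target)
Conditions: HF·pyridine, pyridine, THF, 0 °C to rt
Reagents that add atoms: none
Why: buffered fluoride desilylation should free C14–OH without opening ring B or moving the alkenes.

**Compound list**

1 | (R)-epichlorohydrin | ClC[C@H]1CO1 | starting material
2 | ethynyltrimethylsilane | C#C[Si](C)(C)C | starting material
3 | lithium (trimethylsilyl)acetylide | [Li]C#C[Si](C)(C)C | intermediate (not isolated)
4 | (R)-1-chloro-5-(trimethylsilyl)pent-4-yn-2-ol | ClC[C@H](O)CC#C[Si](C)(C)C | intermediate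
5 | (R)-trimethyl[3-(oxiran-2-yl)prop-1-yn-1-yl]silane | C[Si](C)(C)C#CC[C@@H]1CO1 | intermediate (not isolated)
6 | (R)-6-(trimethylsilyl)hex-1-en-5-yn-3-ol | C=C[C@H](O)CC#C[Si](C)(C)C | intermediate (not isolated)
7 | (R)-hex-1-en-5-yn-3-ol | C=C[C@H](O)CC#C | intermediate
8 | (E)-alkenyldimethylalane of 7 (dimethylaluminium alkoxide) | C=C[C@H](O[Al](C)C)C/C(C)=C/[Al](C)C | intermediate (not isolated)
9 | lithium butyl(dimethyl)alkenylalanate from 8 | C=C[C@H](O[Al](C)C)C/C(C)=C/[Al-](C)(C)CCCC.[Li+] | intermediate (not isolated)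
10 | (2E,5R)-3-methylhepta-2,6-diene-1,5-diol | C=C[C@H](O)C/C(C)=C/CO | intermediate
11 | (2E,5R)-5-hydroxy-3-methylhepta-2,6-dienal | C=C[C@H](O)C/C(C)=C/C=O | intermediate
12 | isobutyltriphenylphosphonium bromide | CC(C)C[P+](c1ccccc1)(c1ccccc1)c1ccccc1.[Br-] | starting material
13 | (2-methylpropylidene)triphenylphosphorane | CC(C)C=P(c1ccccc1)(c1ccccc1)c1ccccc1 | intermediate (not isolated)
14 | (1-iodo-2-methylpropyl)triphenylphosphonium iodide | CC(C)C(I)[P+](c1ccccc1)(c1ccccc1)c1ccccc1.[I-] | intermediate (not isolated)
15 | (1-iodo-2-methylpropylidene)triphenylphosphorane | CC(C)C(I)=P(c1ccccc1)(c1ccccc1)c1ccccc1 | intermediate (not isolated)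
16 | (3R,5E,7Z)-8-iodo-5,9-dimethyldeca-1,5,7-trien-3-ol | C=C[C@H](O)C/C(C)=C/C=C(/C(C)C)I | intermediate
17 | hept-1-en-6-yne | C=CCCCC#C | starting material
18 | 2-chloro-N-methoxy-N-methylacetamide | ClCC(=O)N(C)OC | starting material
19 | lithium hept-6-en-1-yn-1-ide | [Li]C#CCCCC=C | intermediate (not isolated)
20 | lithium 1-chloro-2-[methoxy(methyl)amino]non-8-en-3-yn-2-olate | C=CCCCC#CC(CCl)(O[Li])N(C)OC | intermediate (not isolated)
21 | 1-chloronon-8-en-3-yn-2-one | ClCC(=O)C#CCCCC=C | intermediate
22 | (R)-1-chloronon-8-en-3-yn-2-ol | ClC[C@H](O)C#CCCCC=C | intermediate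
23 | (2S,3Z)-1-chloro-3-(tributylstannyl)nona-3,8-dien-2-ol | ClC[C@H](O)/C(=C/CCCC=C)[Sn](CCCC)(CCCC)CCCC | intermediate
24 | methyl (2Z)-2-[(1R)-2-chloro-1-hydroxyethyl]octa-2,7-dienoate | ClC[C@H](O)/C(=C/CCCC=C)C(=O)OC | intermediate
25 | methyl (2Z)-2-[(1R)-1-(tert-butyldimethylsilyloxy)-2-chloroethyl]octa-2,7-dienoate | ClC[C@H](O[Si](C)(C)C(C)(C)C)/C(=C/CCCC=C)C(=O)OC | intermediate
26 | methyl (2Z)-2-[(1R)-1-(tert-butyldimethylsilyloxy)-2-chloroethyl]-7-oxohept-2-enoate | ClC[C@H](O[Si](C)(C)C(C)(C)C)/C(=C/CCCC=O)C(=O)OC | intermediate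
27 | methyl (2Z)-2-[(1R)-1-(tert-butyldimethylsilyloxy)-2-chloroethyl]-6-formylhepta-2,6-dienoate | ClC[C@H](O[Si](C)(C)C(C)(C)C)/C(=C/CCC(=C)C=O)C(=O)OC | intermediate
28 | (5Z)-6-[(1R)-1-(tert-butyldimethylsilyloxy)-2-chloroethyl]-7-methoxy-2-methylidene-7-oxohept-5-enoic acid | ClC[C@H](O[Si](C)(C)C(C)(C)C)/C(=C/CCC(=C)C(=O)O)C(=O)OC | intermediate
29 | (3R,5E,7Z)-8-iodo-5,9-dimethyldeca-1,5,7-trien-3-yl ester of 28 | C=C[C@H](OC(=O)C(=C)CC/C=C(/[C@H](CCl)O[Si](C)(C)C(C)(C)C)C(=O)OC)C/C(C)=C/C=C(/C(C)C)I | intermediate
30 | butenolide chloride (name as in step 15) | COC(=O)/C(=C\CCC1=C[C@@H](C/C(C)=C/C=C(/C(C)C)I)OC1=O)[C@H](CCl)O[Si](C)(C)C(C)(C)C | intermediate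
31 | butenolide diiodide (name as in step 16) | COC(=O)/C(=C\CCC1=C[C@@H](C/C(C)=C/C=C(/C(C)C)I)OC1=O)[C@H](CI)O[Si](C)(C)C(C)(C)C | intermediate
32 | O-tert-butyldimethylsilyl ether of the target | COC(=O)/C1=C\CCC2=C[C@@H](C/C(C)=C/C=C(/C(C)C)C[C@@H]1O[Si](C)(C)C(C)(C)C)OC2=O | intermediate
33 | CNP0173999.1 | COC(=O)/C1=C\CCC2=C[C@@H](C/C(C)=C/C=C(/C(C)C)C[C@@H]1O)OC2=O | target

**Count and risks**

Total: 18 steps. Longest linear sequence: 13 steps (steps 6 to 18); the west branch (steps 1 to 5) joins at step 14.

Steps most likely to fail: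

1. Step 17 (nickel-electrocatalysed ring closure). Oligomerisation through intermolecular coupling, hydrodeiodination at either carbon, or erosion of the C11=C12 geometry at the alkenylnickel stage may outrun cyclisation. The fallback uses only known reaction types, sets out from acid 28 and alcohol 16, and returns at 32. Acid 28 is converted into its tert-butyl ester F1 (Boc2O, DMAP, tBuOH). Finkelstein exchange (NaI, butan-2-one, 80 °C) gives the iodide F2. F2 is joined to 16 by the intermolecular nickel-catalysed reductive alkenyl–alkyl coupling (NiI2, 4,4'-di-tert-butyl-2,2'-bipyridine, pyridine, NaI, Zn dust, DMPU, 40 °C) to give the open-chain hydroxy diester F3, which already holds the C12–C13 bond. Aqueous H3PO4 (85%) in toluene removes the tert-butyl group to give the seco hydroxy acid F4. Yamaguchi macrolactonisation (2,4,6-trichlorobenzoyl chloride, Et3N, THF; then DMAP, toluene, high dilution) gives the 15-membered lactone F5. Transannular ring-closing metathesis with the catalyst of step 15 then closes ring B and gives 32.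

2. Step 5 (iodo-Wittig olefination). Incomplete iodination of the β-branched ylide, loss of Z-selectivity, or proton transfer from the free hydroxyl may spoil the reaction. The fallback sets out from 11 and returns at 16. The hydroxyl of 11 is silylated (TBSCl, imidazole, DMF) to the silyl ether F6. Ramirez dibromo-olefination (CBr4, PPh3, Zn, CH2Cl2) gives the dibromodiene F7. Trans-selective Negishi coupling with isopropylzinc bromide (Pd(DPEphos)Cl2, THF) replaces the bromine cis to hydrogen and gives the (Z)-bromodiene F8. Copper-catalysed halogen exchange (CuI, NaI, N,N'-dimethylethylenediamine, dioxane, 110 °C) gives the iodide F9, and HF·pyridine frees 16.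

3. Step 9 (oxidative methoxycarbonylation). Protodestannation in acidic methanol may outrun transmetalation, or the terminal alkene may be drawn into oxidative carbonylation. The fallback sets out from 23 and returns at 24. Iodine–tin exchange (I2, CH2Cl2, 0 °C, retention) gives the alkenyl iodide F10, which is carbonylated without an oxidant (PdCl2(PPh3)2, CO 1 atm, MeOH, NaOAc, 50 °C) to give 24.

**Further compounds**

F1 | step 17 | 1-tert-butyl 7-methyl (5Z)-6-[(1R)-1-(tert-butyldimethylsilyloxy)-2-chloroethyl]-2-methylidenehept-5-enedioate | ClC[C@H](O[Si](C)(C)C(C)(C)C)/C(=C/CCC(=C)C(=O)OC(C)(C)C)C(=O)OC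
F2 | step 17 | 1-tert-butyl 7-methyl (5Z)-6-[(1R)-1-(tert-butyldimethylsilyloxy)-2-iodoethyl]-2-methylidenehept-5-enedioate | IC[C@H](O[Si](C)(C)C(C)(C)C)/C(=C/CCC(=C)C(=O)OC(C)(C)C)C(=O)OC
F3 | step 17 | open-chain C12–C13 coupled hydroxy diester (tert-butyl acrylate, free C7 hydroxyl) | C=C[C@H](O)C/C(C)=C/C=C(/C(C)C)C[C@H](O[Si](C)(C)C(C)(C)C)/C(=C/CCC(=C)C(=O)OC(C)(C)C)C(=O)OC
F4 | step 17 | seco hydroxy acid from F3 | C=C[C@H](O)C/C(C)=C/C=C(/C(C)C)C[C@H](O[Si](C)(C)C(C)(C)C)/C(=C/CCC(=C)C(=O)O)C(=O)OC
F5 | step 17 | 15-membered macrolactone (vinyl on C7, exocyclic methylene on C5) | C=C[C@H]1C/C(C)=C/C=C(/C(C)C)C[C@H](O[Si](C)(C)C(C)(C)C)/C(=C/CCC(=C)C(=O)O1)C(=O)OC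
F6 | step 5 | (2E,5R)-5-(tert-butyldimethylsilyloxy)-3-methylhepta-2,6-dienal | C=C[C@H](O[Si](C)(C)C(C)(C)C)C/C(C)=C/C=O
F7 | step 5 | tert-butyl{[(3R,5E)-8,8-dibromo-5-methylocta-1,5,7-trien-3-yl]oxy}dimethylsilane | C=C[C@H](O[Si](C)(C)C(C)(C)C)C/C(C)=C/C=C(Br)Br
F8 | step 5 | tert-butyl{[(3R,5E,7Z)-8-bromo-5,9-dimethyldeca-1,5,7-trien-3-yl]oxy}dimethylsilane | C=C[C@H](O[Si](C)(C)C(C)(C)C)C/C(C)=C/C=C(/C(C)C)Br
F9 | step 5 | tert-butyl{[(3R,5E,7Z)-8-iodo-5,9-dimethyldeca-1,5,7-trien-3-yl]oxy}dimethylsilane | C=C[C@H](O[Si](C)(C)C(C)(C)C)C/C(C)=C/C=C(/C(C)C)I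
F10 | step 9 | (2S,3Z)-1-chloro-3-iodonona-3,8-dien-2-ol | ClC[C@H](O)/C(I)=C/CCCC=C
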